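**Plan**

- Retrosynthesis: the two O–Si bonds are cut first, then the central benzene ring at C1'–C2' and C3'–C4', which gives a 2-pyranone (diene, O1–C2 leaving as CO2) and a silyl ynol ether.
- Enabling feature: ring carbons C1' (benzofuranyl), C6' (prenyl), C5' (OMe) and C4' (H) carry exactly the substituents of C6, C5, C4 and C3 of a 6-aryl-4-methoxy-5-prenyl-2-pyranone. Only the pair C2' (prenyl)/C3' (O) is missing, and that is a prenylated ynol unit.
- The pyranone is cut at the lactone C–O, the aroyl C–C (Claisen) and the prenyl C–C bond, back to methyl acetoacetate. The benzofuran is cut at O–CH2 and C3–C3a, back to 2,4-dihydroxybenzaldehyde. The ynol ether is cut at C–O and at the propargylic C–C bond.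
- Forward order of rings: benzofuran (step 2), pyranone (step 5), benzene (step 9). Three branches converge in steps 4 and 9.
- Stereochemistry: the target has no stereocentre and no configurationally defined alkene. The two bridgehead centres of the cycloadduct vanish with CO2.

Key step: step 9

Remark: enolate, dianion and acetylide salts made by simple deprotonation are treated as the reacting form of their numbered parent; LiN(i-Pr)2, LiN(SiMe3)2 and HC≡CMgBr are taken as commercial THF solutions.

**Route**

Step 1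
Reactants: 1 2,4-dihydroxybenzaldehyde
Product: 2 2-hydroxy-4-(triisopropylsilyloxy)benzaldehyde
Conditions: i-Pr3SiCl (1.05 equiv), imidazole (2.2 equiv), CH2Cl2, 0 → 23 °C
Reagents that add atoms: triisopropylsilyl chloride, CC(C)[Si](Cl)(C(C)C)C(C)C
Why: Silyl ether formation should occur only at the 4-hydroxyl, because the 2-hydroxyl is tied up in a hydrogen bond to the aldehyde and is the less nucleophilic of the two.

Step 2
Reactants: 2 2-hydroxy-4-(triisopropylsilyloxy)benzaldehyde; 3 ethyl bromoacetate
Product: 5 ethyl 6-(triisopropylsilyloxy)-1-benzofuran-2-carboxylate, via aryloxyacetate aldehyde 4 (not isolated)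
Conditions: K2CO3 (2.5 equiv), 4 Å molecular sieves, MeCN, 80 °C
Reagents that add atoms: none
Why: Williamson etherification of the phenol followed by intramolecular aldol condensation of the ester enolate onto the ortho aldehyde (Rap–Stoermer-type benzofuran synthesis) should close the furan ring; the hindered silyl ether and anhydrous carbonate are chosen to keep the aryl O–Si bond intact.

Step 3
Reactants: 6 methyl acetoacetate; 7 prenyl bromide (1-bromo-3-methylbut-2-ene)
Product: 8 methyl 7-methyl-3-oxooct-6-enoate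
Conditions: LiN(i-Pr)2 (2.1 equiv), THF, 0 °C; 7, 0 → 23 °C; AcOH
Reagents that add atoms: none
Why: Weiler dianion alkylation: the terminal (γ) carbanion of the acetoacetate dianion is the more reactive site and should displace the primary allylic bromide in an SN2 reaction.

Step 4
Reactants: 8 methyl 7-methyl-3-oxooct-6-enoate; 5 ethyl 6-(triisopropylsilyloxy)-1-benzofuran-2-carboxylate
Product: 9 methyl 7-methyl-3-oxo-4-[6-(triisopropylsilyloxy)-1-benzofuran-2-carbonyl]oct-6-enoate (racemic, keto–enol mixture)
Conditions: 8 (2.2 equiv), LiN(i-Pr)2 (4.4 equiv), THF, 0 °C; 5 (1.0 equiv), −78 → 0 °C; AcOH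
Reagents that add atoms: none
Why: Claisen-type C-acylation of the β-keto ester dianion at its γ-carbon by the electrophilic heteroaryl ester (Huckin–Weiler acylation) should give the 3,5-diketo ester; the excess dianion absorbs the proton of the more acidic product.

Step 5
Reactants: 9 methyl 7-methyl-3-oxo-4-[6-(triisopropylsilyloxy)-1-benzofuran-2-carbonyl]oct-6-enoate
Product: 10 4-hydroxy-5-(3-methylbut-2-en-1-yl)-6-[6-(triisopropylsilyloxy)-1-benzofuran-2-yl]-2H-pyran-2-one
Conditions: DBU (1.5 equiv), toluene (anhydrous), 60 °C; aq citric acid work-up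
Reagents that add atoms: none
Why: Base-mediated lactonisation of the C5 enol oxygen onto the methyl ester, the standard closure of 3,5-diketo esters, should give the conjugated 4-hydroxy-2-pyranone with loss of methanol.

Step 6
Reactants: 10 4-hydroxy-5-(3-methylbut-2-en-1-yl)-6-[6-(triisopropylsilyloxy)-1-benzofuran-2-yl]-2H-pyran-2-one
Product: 11 4-methoxy-5-(3-methylbut-2-en-1-yl)-6-[6-(triisopropylsilyloxy)-1-benzofuran-2-yl]-2H-pyran-2-one
Conditions: Me2SO4 (1.2 equiv), K2CO3 (2 equiv), acetone, 23 → 45 °C
Reagents that add atoms: dimethyl sulfate, COS(=O)(=O)OC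
Why: O-methylation of the vinylogous acid with a hard methylating agent and carbonate in acetone is the established way to the 4-methoxy-2-pyranone rather than the 2-methoxy-4-pyranone or a C3-methylated product.

Step 7
Reactants: 12 ethynylmagnesium bromide; 7 prenyl bromide
Product: 13 5-methylhex-4-en-1-yne
Conditions: HC≡CMgBr (1.5 equiv), CuBr·SMe2 (5 mol %), THF, 0 → 23 °C; fractional distillation
Reagents that add atoms: none
Why: Copper-catalysed allylic substitution by the alkynyl Grignard reagent should take place at the unhindered primary terminus of the prenyl bromide and give the skipped enyne; excess acetylide suppresses double alkylation.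

Step 8
Reactants: 13 5-methylhex-4-en-1-yne
Product: 15 triisopropyl[(5-methylhex-4-en-1-yn-1-yl)oxy]silane, via lithium ynolate 14 (not isolated)
Conditions: LiN(SiMe3)2, THF, −78 °C; t-BuOOLi (from t-BuOOH and LiN(SiMe3)2), −78 → 0 °C; i-Pr3SiOTf, −78 → 0 °C; NaHCO3 work-up
Reagents that add atoms: tert-butyl hydroperoxide, CC(C)(C)OO; triisopropylsilyl trifluoromethanesulfonate, CC(C)[Si](OS(=O)(=O)C(F)(F)F)(C(C)C)C(C)C
Why: Julia oxidation of the lithium acetylide by lithium tert-butyl peroxide gives the ynolate, which the bulky silyl triflate should trap on oxygen rather than carbon; the weak amide base leaves the doubly activated CH2 untouched.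

Step 9
Reactants: 11 4-methoxy-5-(3-methylbut-2-en-1-yl)-6-[6-(triisopropylsilyloxy)-1-benzofuran-2-yl]-2H-pyran-2-one; 15 triisopropyl[(5-methylhex-4-en-1-yn-1-yl)oxy]silane
Product: 17 2-[3-methoxy-2,6-bis(3-methylbut-2-en-1-yl)-5-(triisopropylsilyloxy)phenyl]-6-(triisopropylsilyloxy)-1-benzofuran, via bridged bicyclic lactone 16 (not isolated)
Conditions: 15 (2.0 equiv), AgNTf2 (10 mol %), 4 Å molecular sieves, ClCH2CH2Cl, 23 → 60 °C
Reagents that add atoms: none
Why: AgNTf2 is expected to bind the lactone carbonyl of 11 and raise the electrophilicity of C6, the δ-terminus of the dienoate, which is attacked by the nucleophilic prenyl-bearing carbon of 15; the silyl ketenium carbon so formed is captured by the dienolate carbon C3, completing an asynchronous inverse-demand [4+2] cycloaddition (C1'–C2' and C3'–C4') to the 2-oxabicyclo[2.2.2]octadienone 16. Retro-[4+2] loss of CO2 from 16 is driven by aromatisation and delivers the benzene ring directly. The closest known reactions are the benzannulations of 2-pyranones with ynamines and with siloxyalkynes under silver or triflimide promotion, and the silver-catalysed inverse-demand cycloadditions of siloxyalkynes with 1,2-diazines; a 4-methoxy-6-aryl pyranone is an untested and electronically reluctant member of the class. The one ring closed, the central benzene ring, arises by intermolecular [4+2] annulation, its second bond by six-membered closure of the dienolate onto the ketenium carbon. No stereocentre is set, since the two bridgehead centres of racemic 16 are destroyed on loss of CO2. The step needs head-to-tail regioselectivity, secured by the matched polarisation of the partners (alkyne carbon β to oxygen nucleophilic, pyranone C6 electrophilic, C3 nucleophilic), and chemoselectivity over the prenyl alkenes and the benzofuran, which are unpolarised and should not be activated by the silver salt.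

Step 10
Reactants: 17 2-[3-methoxy-2,6-bis(3-methylbut-2-en-1-yl)-5-(triisopropylsilyloxy)phenyl]-6-(triisopropylsilyloxy)-1-benzofuran
Product: 18 2-[5-hydroxy-3-methoxy-2,6-bis(3-methylbut-2-en-1-yl)phenyl]-1-benzofuran-6-ol (CNP0324103.0)
Conditions: Bu4NF (2.5 equiv), AcOH (2.5 equiv), THF, 0 → 23 °C
Reagents that add atoms: none
Why: Fluoride cleaves both aryl O–Si bonds (silyl ether deprotection), and the acetic acid buffer keeps the electron-rich prenylated phenoxides from oxidising or cyclising.

**Compound list**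

1 | 2,4-dihydroxybenzaldehyde | O=Cc1ccc(O)cc1O | starting material
2 | 2-hydroxy-4-(triisopropylsilyloxy)benzaldehyde | O=Cc1ccc(O[Si](C(C)C)(C(C)C)C(C)C)cc1O | intermediate
3 | ethyl bromoacetate | CCOC(=O)CBr | starting material
4 | ethyl 2-[2-formyl-5-(triisopropylsilyloxy)phenoxy]acetate | CCOC(=O)COc1cc(O[Si](C(C)C)(C(C)C)C(C)C)ccc1C=O | intermediate
5 | ethyl 6-(triisopropylsilyloxy)-1-benzofuran-2-carboxylate | CCOC(=O)c1cc2ccc(O[Si](C(C)C)(C(C)C)C(C)C)cc2o1 | intermediate
6 | methyl acetoacetate | COC(=O)CC(C)=O | starting material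
7 | prenyl bromide (1-bromo-3-methylbut-2-ene) | CC(C)=CCBr | starting material
8 | methyl 7-methyl-3-oxooct-6-enoate | COC(=O)CC(=O)CCC=C(C)C | intermediate
9 | methyl 7-methyl-3-oxo-4-[6-(triisopropylsilyloxy)-1-benzofuran-2-carbonyl]oct-6-enoate (racemic) | COC(=O)CC(=O)C(CC=C(C)C)C(=O)c1cc2ccc(O[Si](C(C)C)(C(C)C)C(C)C)cc2o1 | intermediate
10 | 4-hydroxy-5-(3-methylbut-2-en-1-yl)-6-[6-(triisopropylsilyloxy)-1-benzofuran-2-yl]-2H-pyran-2-one | O=c1cc(O)c(CC=C(C)C)c(-c2cc3ccc(O[Si](C(C)C)(C(C)C)C(C)C)cc3o2)o1 | intermediate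
11 | 4-methoxy-5-(3-methylbut-2-en-1-yl)-6-[6-(triisopropylsilyloxy)-1-benzofuran-2-yl]-2H-pyran-2-one | COc1cc(=O)oc(-c2cc3ccc(O[Si](C(C)C)(C(C)C)C(C)C)cc3o2)c1CC=C(C)C | intermediate
12 | ethynylmagnesium bromide | C#C[Mg]Br | starting material
13 | 5-methylhex-4-en-1-yne | C#CCC=C(C)C | intermediate
14 | lithium 5-methylhex-4-en-1-yn-1-olate | [Li+].[O-]C#CCC=C(C)C | intermediate
15 | triisopropyl[(5-methylhex-4-en-1-yn-1-yl)oxy]silane | CC(C)=CCC#CO[Si](C(C)C)(C(C)C)C(C)C | intermediate
16 | 5-methoxy-6,7-bis(3-methylbut-2-en-1-yl)-8-(triisopropylsilyloxy)-1-[6-(triisopropylsilyloxy)-1-benzofuran-2-yl]-2-oxabicyclo[2.2.2]octa-5,7-dien-3-one (racemic) | O=C1OC2(c3cc4ccc(O[Si](C(C)C)(C(C)C)C(C)C)cc4o3)C(CC=C(C)C)=C(OC)C1C(O[Si](C(C)C)(C(C)C)C(C)C)=C2CC=C(C)C | intermediate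
17 | 2-[3-methoxy-2,6-bis(3-methylbut-2-en-1-yl)-5-(triisopropylsilyloxy)phenyl]-6-(triisopropylsilyloxy)-1-benzofuran | COc1cc(O[Si](C(C)C)(C(C)C)C(C)C)c(CC=C(C)C)c(-c2cc3ccc(O[Si](C(C)C)(C(C)C)C(C)C)cc3o2)c1CC=C(C)C | intermediate
18 | 2-[5-hydroxy-3-methoxy-2,6-bis(3-methylbut-2-en-1-yl)phenyl]-1-benzofuran-6-ol | COc1cc(O)c(CC=C(C)C)c(-c2cc3ccc(O)cc3o2)c1CC=C(C)C | target

**Count**

Total steps: 10. Longest linear sequence: 7 steps (steps 1, 2, 4, 5, 6, 9, 10).

**Steps most likely to fail**

Step 9. The donor-substituted, fully substituted pyranone may fail to engage the ynol ether. The alkyne may instead be consumed by silver-promoted self-condensation or hydrolysis, or it may add at the methoxy-bearing C4 rather than C6. The fallback closes the benzene ring by carbonyl condensation instead of cycloaddition and sets out from ester 5 and prenyl bromide 7. Pentane-2,4-dione is alkylated at a terminal carbon through its dianion (LiN(i-Pr)2, 2 equiv, THF, 0 °C; 7) to give 7-methyloct-6-ene-2,4-dione F1. A second dianion alkylation at the other terminus gives 2,12-dimethyltrideca-2,11-diene-6,8-dione F2. The dianion of F2 is acylated at a terminal carbon by 5 (Claisen condensation) to give 9-methyl-2-(3-methylbut-2-en-1-yl)-1-[6-(triisopropylsilyloxy)-1-benzofuran-2-yl]dec-8-ene-1,3,5-trione F3. Intramolecular aldol condensation of C6 onto the aryl ketone under anhydrous base (DBU, toluene, 80 °C), followed by tautomerisation, should give 4,6-bis(3-methylbut-2-en-1-yl)-5-[6-(triisopropylsilyloxy)-1-benzofuran-2-yl]benzene-1,3-diol F4. Its two hydroxyls are equivalent, so monomethylation (MeI, 1 equiv, K2CO3, acetone; diol and diether separated, diol recycled) gives a single monoether, 5-methoxy-2,4-bis(3-methylbut-2-en-1-yl)-3-[6-(triisopropylsilyloxy)-1-benzofuran-2-yl]phenol F5. Bu4NF/AcOH then rejoins the route at target 18.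

Step 4. Acylation at the secondary carbanion may stall through proton transfer from the acidic product to the dianion, O-acylation or retro-Claisen cleavage. The fallback replaces the Claisen condensation by an aldol addition and oxidation, and sets out from 5 and 8. Ester 5 is reduced with i-Bu2AlH (CH2Cl2, −78 → 0 °C) to [6-(triisopropylsilyloxy)-1-benzofuran-2-yl]methanol F6. This is oxidised with MnO2 (CH2Cl2) to 6-(triisopropylsilyloxy)-1-benzofuran-2-carbaldehyde F7. The dianion of 8 adds to F7 at −78 °C to give methyl 4-{hydroxy[6-(triisopropylsilyloxy)-1-benzofuran-2-yl]methyl}-7-methyl-3-oxooct-6-enoate F8 as a diastereomer mixture. Dess–Martin periodinane oxidises the carbinol, and the route is rejoined at diketo ester 9.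

Step 2. The aryl silyl ether may be lost under hot carbonate, after which the freed phenoxide is alkylated, or the sequence may stop at the uncyclised ether. The fallback carries the oxygen through the annulation as a benzyl ether and sets out from 1. Selective 4-O-benzylation (BnBr, NaHCO3, MeCN, 80 °C) gives 4-(benzyloxy)-2-hydroxybenzaldehyde F9. Alkylation with 3 and cyclisation (K2CO3, DMF, 100 °C) proceed through ethyl 2-[5-(benzyloxy)-2-formylphenoxy]acetate F10 to ethyl 6-(benzyloxy)-1-benzofuran-2-carboxylate F11. Hydrogenolysis (H2, Pd/C, EtOAc, 23 °C) gives ethyl 6-hydroxy-1-benzofuran-2-carboxylate F12. Silylation (i-Pr3SiCl, imidazole, CH2Cl2) rejoins the route at 5.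

Further compounds
F1 | step 9 | 7-methyloct-6-ene-2,4-dione | CC(=O)CC(=O)CCC=C(C)C
F2 | step 9 | 2,12-dimethyltrideca-2,11-diene-6,8-dione | CC(C)=CCCC(=O)CC(=O)CCC=C(C)C
F3 | step 9 | 9-methyl-2-(3-methylbut-2-en-1-yl)-1-[6-(triisopropylsilyloxy)-1-benzofuran-2-yl]dec-8-ene-1,3,5-trione (racemic) | CC(C)=CCCC(=O)CC(=O)C(CC=C(C)C)C(=O)c1cc2ccc(O[Si](C(C)C)(C(C)C)C(C)C)cc2o1
F4 | step 9 | 4,6-bis(3-methylbut-2-en-1-yl)-5-[6-(triisopropylsilyloxy)-1-benzofuran-2-yl]benzene-1,3-diol | CC(C)=CCc1c(O)cc(O)c(CC=C(C)C)c1-c1cc2ccc(O[Si](C(C)C)(C(C)C)C(C)C)cc2o1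
F5 | step 9 | 5-methoxy-2,4-bis(3-methylbut-2-en-1-yl)-3-[6-(triisopropylsilyloxy)-1-benzofuran-2-yl]phenol | COc1cc(O)c(CC=C(C)C)c(-c2cc3ccc(O[Si](C(C)C)(C(C)C)C(C)C)cc3o2)c1CC=C(C)C
F6 | step 4 | [6-(triisopropylsilyloxy)-1-benzofuran-2-yl]methanol | OCc1cc2ccc(O[Si](C(C)C)(C(C)C)C(C)C)cc2o1
F7 | step 4 | 6-(triisopropylsilyloxy)-1-benzofuran-2-carbaldehyde | O=Cc1cc2ccc(O[Si](C(C)C)(C(C)C)C(C)C)cc2o1
F8 | step 4 | methyl 4-{hydroxy[6-(triisopropylsilyloxy)-1-benzofuran-2-yl]methyl}-7-methyl-3-oxooct-6-enoate (diastereomer mixture, racemic) | COC(=O)CC(=O)C(CC=C(C)C)C(O)c1cc2ccc(O[Si](C(C)C)(C(C)C)C(C)C)cc2o1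
F9 | step 2 | 4-(benzyloxy)-2-hydroxybenzaldehyde | O=Cc1ccc(OCc2ccccc2)cc1O
F10 | step 2 | ethyl 2-[5-(benzyloxy)-2-formylphenoxy]acetate | CCOC(=O)COc1cc(OCc2ccccc2)ccc1C=O
F11 | step 2 | ethyl 6-(benzyloxy)-1-benzofuran-2-carboxylate | CCOC(=O)c1cc2ccc(OCc3ccccc3)cc2o1
F12 | step 2 | ethyl 6-hydroxy-1-benzofuran-2-carboxylate | CCOC(=O)c1cc2ccc(O)cc2o1
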